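The constants send each substrate molecule to a fork: it turns into target by itself, or it meets reagent and turns into a side product.

    substrate + reagent → side product A (k1 = 270 /M/s)
    substrate → target (k2 = 0.145 /s)
    substrate + reagent → side product B (k3 = 2530 /M/s)
    2 reagent → self-condensation product (k4 = 174 /M/s)

| flask | substrate | reagent | remark | time |
|---|---|---|---|---|
| Sunday's | 0.0020 M | 1.00 equiv | a single well-mixed tank run continuously and read at steady state, 6.0 s in it on average |  |
| Tuesday's | 0.0020 M | 1.00 equiv (fed, over 4.80 s) | a stirred flask in which reagent is dosed at a steady rate over 4.80 s without added volume, worked up at 6.0 s | 6.0 s |
| Thursday's | 0.0020 M (fed, over 4.80 s) | 1.00 equiv | a stirred flask in which substrate is dosed at a steady rate over 4.80 s without added volume, worked up at 6.0 s | 6.0 s |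
| Wednesday's | 0.0020 M | 1.00 equiv | everything together in a closed stirred flask, run for 6.0 s | 6.0 s |

- where a step has two of a species, its rate is k times that concentration squared, and two are used at each turn
- the stated concentrations are those of everything mixed, before any reaction; amounts are the same in each set-up
- the feed brings no volume worth counting
- run time (Tuesday's): 6.0 s

* the set-up with the highest amount of target at the outlet or at the end, in percent of the substrate put in ("none" if the first two lie within 2 percentage points) (Sunday's / Tuesday's / Thursday's / Wednesday's / none)
* amount of target at the outlet or at the end, in percent of the substrate put in, Sunday's
* amount of target at the outlet or at the end, in percent of the substrate put in, Tuesday's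
* amount of target at the outlet or at the end, in percent of the substrate put in, Thursday's
* amount of target at the outlet or at the end, in percent of the substrate put in, Wednesday's

Per substrate molecule, the two reagent steps together run at 2800 /M/s times [reagent]. At steady [reagent] they are pseudo-first-order, and the step to target runs at 0.145 /s. The [reagent] that makes the two routes equally likely is their ratio, 5.18 × 10⁻⁵ M, and I call it the even-odds level. A molecule's chance of target is the level divided by the level plus [reagent]. In Wednesday's flask the charged [reagent] of 0.00200 M lies far above the level, so the chance there starts at 2.52%.

Two chemists argue over how to bring [reagent] down to the level. The first doses reagent, as in Tuesday's flask. That dose brings 4.17 × 10⁻⁴ M/s. With substrate still at 0.0020 M, the reagent steps balance the dose at a [reagent] of 7.44 × 10⁻⁵ M, above the level. So in Tuesday's flask, once that balance stands, the chance is near 41.0%, and the balancing [reagent] climbs as substrate is used.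

The second chemist charges reagent first and doses substrate, as in Thursday's flask, so that reagent destroys itself. By the self-condensation step alone, the first half-life of reagent is 1.44 s, shorter than the dose of 4.80 s.

The first chemist answers that this decay slows as [reagent] falls. Reckoned by that step alone, with the reagent taken up by substrate left out of the sum, Thursday's [reagent] at the end of the dose is 4.61 × 10⁻⁴ M, which is 8.90 levels. The last substrate in Thursday's flask then has 1.20 s left, less than its half-life by the step to target, 4.78 s. I side with the first chemist at 6.0 s, but my reckoning stops at these chances and gives no yields.

The forecast takes the same side and does give yields. It names Tuesday's, with 12.2% for Sunday's tank, 29.2% for Tuesday's flask, 16.7% for Thursday's flask and 9.3% for Wednesday's flask. Of Thursday's flask it says: “Late substrate survives, but there is little time left”.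

The simulation gives 12.1% for Sunday's tank, 29.0% for Tuesday's flask, 16.7% for Thursday's flask and 9.34% for Wednesday's flask, so Tuesday's comes out highest at 6.0 s. The second chemist's recipe comes out ahead in the longer run: at 60.0 s Thursday's flask gives 48.2%, more than the 29.0% of Tuesday's flask at that time. Tuesday's yield stays put over a tenfold time, and read as a chance at the fork it equals the chance at a steady [reagent] of 1.27 × 10⁻⁴ M, or 2.45 levels. Thursday's 48.2% at 60.0 s, read the same way, equals the chance at 5.57 × 10⁻⁵ M, or 1.07 levels.

All constants stand for no real mixture.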